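In a one-step world, starting complex is lost in proportion to itself and to free incoming ligand, so free incoming ligand is the concentration to watch, and the decay of starting complex can read it.

| setting | ochre | amber | flask |
|---|---|---|---|
| starting complex | 0.27 M | 0.27 M | 0.27 M |
| incoming ligand | 0.81 M | 0.81 M | 0.810 M |
| scavenger | 0.081 M | 0.12 M | 0.0810 M |
| remark | the very flask that is asked about, followed so far | run made earlier |  |
| time |  |  | 3.0 h |

ochre run (percent of the starting complex charged)

| time / min | starting complex / % | complex with two exchanged / % |
|---|---|---|
| 5.00 | 94.0 | 0.5 |
| 10.0 | 86.6 | 3.7 |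
| 15.0 | 84.5 | 4.0 |
| 20.0 | 76.9 | 5.3 |
| 25.0 | 75.0 | 7.6 |
| 30.0 | 73.2 | 9.4 |
| 40.0 | 68.2 | 12.4 |

amber run (percent of the starting complex charged)

| time / h | starting complex / % | complex with two exchanged / % |
|---|---|---|
| 0.167 | 87.8 | 3.7 |
| 0.500 | 71.2 | 8.4 |
| 0.833 | 63.1 | 16.6 |
| 1.33 | 50.8 | 24.7 |
| 2.00 | 38.8 | 37.6 |
| 2.50 | 35.7 | 43.8 |
| 3.00 | 32.3 | 48.7 |

(scatter of a reading: 1 percentage point)

- the earlier runs were read with a standard deviation of 1 percentage point
- the earlier runs do not show how much of incoming ligand is bound; that part of a forecast is a guess

- part of the starting complex that has reacted at 3.0 h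
- share of free incoming ligand in free incoming ligand and idle adduct together, at 3.0 h

The readings of ochre at 10.0 min and amber at 0.167 h, pooled, give a pseudo-first-order constant of 0.821 /h, and dividing by the charged ligand gives the decay constant per molar of free incoming ligand, 1.01 /M/h, a reading with its scatter. One extreme holds the ligand at its charge and leaves 8.52% of the starting complex at 3.0 h. The other holds it from the outset at the level of amber's last hour, whose constant is 0.183 /h, and leaves 57.8%. The ochre flask should lie between them, since the late constant is smaller than the early one, and amber, charged with 0.12 M of scavenger against ochre's 0.081 M but reading close to ochre so far, stands at 67.7% reacted at 3.00 h, which this reckoning takes for ochre.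

Amber's late constant, taken for ochre too, reads free incoming ligand at 0.181 M. If each exchange frees one leaving ligand, amber's readings count 0.314 M freed; if ochre's scavenger takes its whole charge of 0.0810 M and the remaining 0.233 M binds incoming ligand as idle adduct, this estimate puts the free share near 43.7%.

The forecast stays close on the first answer with 68% but parts on the second with 87%, adding “If binding is partial, fr is higher”.

The flask gives 67.2% reacted and a free share of 49.7%, holding 0.203 M of idle adduct beside 24.8% of its incoming ligand free at 3.00 h.

    starting complex + incoming ligand → leaving ligand + complex with one exchanged (k = 2.90 × 10⁻⁴ /M/s)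
    complex with one exchanged + incoming ligand → leaving ligand + complex with two exchanged (k = 6.40 × 10⁻⁴ /M/s)
    leaving ligand + incoming ligand ⇌ idle adduct, settled at all times (K = 41.0 /M)
    scavenger + leaving ligand → scavenged by-product (k = 0.130 /M/s)
    incoming ligand ⇌ dormant form (K = 0.420, k = 2.50 × 10⁻⁴ /s)

At 1.01 /M/h, that free ligand means a decay constant of 0.204 /h. The neighbouring flask charged with 1.4 M of incoming ligand ends with 31% of its charge free, which means 0.434 /h, twice the flask's constant, and that neighbour has 86.4% of its starting complex reacted.

(All runs are simulated for substances that don't exist, and the scatter is random.)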